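**Remarks on the chemistry (assumptions)**
- Locants: lactone O1, C2 (carbonyl), C3, C4, C5; C7 is the benzylic methylene on C3 (ring A = 4-hydroxy-3-methoxyphenyl); C7' is the carbinol carbon on C4 (ring B = 3,4-dimethoxyphenyl). Re-derived from the SMILES, the target is (3R,4R,7'S) with the two ring substituents trans.
- The sense of induction of the chiral pyridine–oxazoline ligand in step 3 cannot be derived from first principles. The (S)-ligand is written; its mirror image is used if a test run shows that it favours the other alkene face.

## Structural features

The target is a γ-butyrolactone of the dibenzylbutyrolactone lignan type, oxygenated at the benzylic carbon of the C4 side chain. C3 carries a 4-hydroxy-3-methoxybenzyl group (C7, ring A); C4 carries the secondary carbinol carbon C7', which is bonded to ring B. Three stereocentres stand in a row: C3 (R), C4 (R) and C7' (S). The C7' hydroxyl is the fragile point. It sits on an electron-rich benzylic carbon, so acid can ionise it (Friedel–Crafts closure onto ring A) and hydrogen can cleave it; it is also γ to the lactone carbonyl, so base can cause translactonisation. C3 is epimerisable and the free phenol is oxidisable. The ring itself is easy; the difficulty is to create one stereocentre catalytically and relay it to the other two. A hydrogen can be delivered to C3 kinetically only anti to the C4 substituent (giving cis), so trans must come from equilibration, and C4 turns acidic as soon as C7' is a carbonyl. The key step exploits the linear array ring A–C7–C3–C4 together with the ester bridge C2–O1–C5: an aryl nucleophile, a propiolate (C7, C3, C2) and an allylic alkene (C4, C5) are zipped together, forming C7–aryl and C3–C4 and setting C4.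

## Logic of the disconnections

**16 from 15.** The C7'–H bond is cut, leaving an aryl ketone. The carbinol is the most sensitive function, so it is made in the last step under nearly neutral catalytic conditions. This removes the C7' stereocentre from all earlier intermediates. The forward step must be reagent-controlled in a hindered, electron-rich ketone and must not touch C3.

**15 from 14.** The phenol O–benzyl bond is cut. Ring A must stay masked through the periodate, organomagnesium and periodinane stages, and the mask must come off before the hydrogenolysis-prone carbinol exists. The forward hydrogenolysis has to stop short of the aryl ketone.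

**14 from 13, and 13 from 10 and 11 (through 12).** The C7'–ring B bond is cut, with an oxidation-level adjustment. Ring B becomes a purchased aryl bromide and the lactone half shrinks to a formyl lactone. Because the carbinol is oxidised at once, the facial selectivity of the addition is irrelevant. The forward addition must pick the aldehyde over the lactone and must not enolise an aldehyde whose enolate can expel the ring carboxylate.

**10 from 8 (through 9).** The formyl group is traced back to a vinyl group, a latent carbonyl that is inert to the cascade and to conjugate reduction. The demand falls on 8: it must be free of its C3 epimer before C4 becomes acidic, because a cis contaminant would later epimerise at C4 and end up in the enantiomeric series.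

**8 from 6 (through 7).** The C7–H and C3–H bonds are removed, returning the C3=C7 double bond. This shifts the C3 problem to an equilibration next to a non-acidic C4 centre. The forward reduction must be 1,4-selective and leave the vinyl group; base may be added only when 6 is gone, since 6 would isomerise to an achiral endocyclic butenolide.

**6 from 4 and 5.** The C7–aryl and C3–C4 bonds are cut together, which opens the ring and removes the only stereocentre. What remains is an achiral enyne ester and a purchasable boronic acid. The forward step needs aryl-to-C7 regiochemistry, ring closure faster than protonolysis, ligand control of the alkene face, and a catalyst that stays divalent. The precursor 4 is kept as it is: the terminal alkyne supplies the C7 hydrogen, the Z-alkene is the geometry for which nitrogen-ligand control of this insertion is known, and the acetate both terminates the cycle and blocks β-hydride elimination.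

**4 from 2 and 3; 2 from 1.** Two ester C–O bonds are cut, leading to bulk chemicals. The only demands are mono-functionalisation of a symmetrical diol and an esterification mild enough for a propiolate.

## Other disconnections considered

**Alternative 1: Baeyer–Villiger desymmetrisation.**
- **Cut:** the O1–C5 bond, contracting the lactone to a cyclobutanone.
- **Forward step:** 3-[(S)-(tert-butyldimethylsilyloxy)(3,4-dimethoxyphenyl)methyl]cyclobutanone A1 is oxidised by a peracid under Sc(OTf)3 and a chiral N,N'-dioxide ligand. The catalyst chooses which methylene migrates in the Criegee adduct and so creates C4, giving (R)-4-[(S)-(tert-butyldimethylsilyloxy)(3,4-dimethoxyphenyl)methyl]dihydrofuran-2(3H)-one A2. Ring A would enter by alkylating the enolate of A2 with 4-benzyloxy-3-methoxybenzyl bromide A3, giving the protected lactone A4; desilylation and debenzylation would follow.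
- **In favour:** the C7' carbinol is in place and protected before the ring exists, so no late ketone reduction is needed. C3 is set by C–C bond formation anti to the large C4 substituent, which is kinetic trans control. On this point the alternative is better than the chosen plan, which can only equilibrate C3. It also avoids adding an organometallic to an epimerisable aldehyde.
- **Against:** A1 is not purchasable and needs its own asymmetric synthesis of C7' (roughly five to six steps). Its two methylenes are diastereotopic, so catalyst and substrate preferences may oppose each other. Both protecting groups must be removed from a molecule that already contains the fragile carbinol: hydrogenolysis next to a benzylic C–O bond, and fluoride next to a γ-hydroxy lactone.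
- **Comparison:** structurally, it builds the C4–C7' half first and adds ring A last, the reverse of the chosen order. Mechanistically, both plans let a chiral catalyst set C4 on a prochiral element. The precedent for desymmetrising simple 3-substituted cyclobutanones is at least as firm as that for the arylative cascade, so on the key step the alternative is equal or better, apart from the unknown influence of the neighbouring stereocentre. In step count it is somewhat longer (about ten to eleven against nine) and ends with riskier deprotections.

**Alternative 2: Formaldehyde aldol–lactonisation.**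
- **Cut:** C4–C5 and C5–O1, with C5 supplied by formaldehyde.
- **Forward step:** the ketone enolate (C4) of (R)-2-(4-benzyloxy-3-methoxybenzyl)-4-(3,4-dimethoxyphenyl)-4-oxobutanoic acid A5 adds to formaldehyde in aqueous NaOH; acidification closes the lactone to (3R,4R)-3-(4-benzyloxy-3-methoxybenzyl)-4-(3,4-dimethoxybenzoyl)dihydrofuran-2(3H)-one A6, which is the same substance as 14.
- **In favour:** cheap and metal-free. C4 is α to the ketone, so the trans arrangement arises by equilibration next to a fixed C3, with no epimer to separate. This is better than step 4 of the chosen plan. It lands directly on 14, so the last two steps are shared, and the cleavage, addition and oxidation steps are not needed.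
- **Against:** all chirality must be put into the single centre of A5 beforehand, by an auxiliary alkylation or an asymmetric hydrogenation (some four to five steps). In aqueous base the C4 methylene can be hydroxymethylated twice or the aldol can dehydrate. The β-acyloxy ketone reopens by elimination in base, so the outcome depends on the acidification.
- **Comparison:** structurally, the ring is closed by inserting one carbon at C5 instead of by forming C3–C4. Mechanistically, diastereocontrol is thermodynamic (equal or better for the trans relation), but the key step creates no chirality, whereas the chosen key step does. In step count it is comparable and possibly one step shorter, if A5 can be made as briefly as estimated.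

**Alternative 3: Palladium cyclocarbonylation.**
- **Cut:** C2–O1 and C2–C3, with C2 supplied by carbon monoxide.
- **Forward step:** the alkynol (2R,3S)-2-[(4-benzyloxy-3-methoxyphenyl)ethynyl]-3-(tert-butyldimethylsilyloxy)-3-(3,4-dimethoxyphenyl)propan-1-ol A7 reacts with CO under PdCl2(PPh3)2 and SnCl2. Syn addition of an alkoxycarbonylpalladium unit across the alkyne and protonolysis give (R,E)-3-(4-benzyloxy-3-methoxybenzylidene)-4-[(S)-(tert-butyldimethylsilyloxy)(3,4-dimethoxyphenyl)methyl]dihydrofuran-2(3H)-one A8. Conjugate reduction and equilibration would lead to A4, then deprotection.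
- **In favour:** both rings, C4 and C7' are present before the lactone closes, so only about three steps follow the key step against six in the chosen plan. This is its clear advantage. The C3 equilibration takes place beside a large, non-acidic C4 substituent, which should give a stronger trans bias than the vinyl group allows; this is also better than the chosen plan.
- **Against:** A7 has two contiguous stereocentres that must be built in open-chain form (about seven steps), and the key step creates none. Pressurised, toxic CO is needed. Internal aryl alkynes are slower substrates than the terminal alkynols for which the method is established. SnCl2 is a Lewis acid next to an electron-rich benzylic silyl ether. The late deprotection problem of alternative 1 returns.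
- **Comparison:** structurally, both plans pass through an E-benzylidene lactone and the same conjugate reduction; A8 is fully decorated, 6 is minimal. Mechanistically, the carbonylation fixes only alkene geometry, while the chosen cascade fixes geometry and C4. Overall the alternative is longer (about eleven steps) despite its shorter end game.

Key step: step 3

## Route

**Step 1**
Reactants: 1 (Z)-but-2-ene-1,4-diol
Product: 2 (Z)-4-hydroxybut-2-en-1-yl acetate
Conditions: 1 (4 equiv), Ac2O (1 equiv), Et3N, DMAP (cat.), CH2Cl2, 0 °C
Reagents that add atoms: acetic anhydride, CC(=O)OC(C)=O
Why: Statistical monoacylation of a symmetrical diol with nucleophilic catalysis; the fourfold excess of the water-soluble diol suppresses the diacetate and is washed out, and the Z geometry is untouched.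

**Step 2**
Reactants: 2 (Z)-4-hydroxybut-2-en-1-yl acetate; 3 propiolic acid
Product: 4 (Z)-4-acetoxybut-2-en-1-yl propiolate
Conditions: DCC (1.1 equiv), DMAP (5 mol %), CH2Cl2, −20 to 0 °C
Reagents that add atoms: none
Why: Steglich esterification through the O-acylisourea; the low temperature and the small amount of DMAP hold back conjugate addition of the amine to the propiolate, and the allylic acetate is inert.

**Step 3**
Reactants: 4 (Z)-4-acetoxybut-2-en-1-yl propiolate; 5 (4-benzyloxy-3-methoxyphenyl)boronic acid
Product: 6 (R,E)-3-(4-benzyloxy-3-methoxybenzylidene)-4-vinyldihydrofuran-2(3H)-one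
Conditions: Pd(OAc)2 (5 mol %), (S)-t-BuPyOx (6 mol %), 5 (1.3 equiv), H2O (5 equiv), ClCH2CH2Cl, 40 °C, N2
Reagents that add atoms: none
Why: Transmetalation from boron gives an aryl complex of divalent palladium on the chiral N,N-ligand, and syn carbopalladation of the propiolate puts the aryl group on the terminal carbon C7 and palladium on C3, as both the polarisation of the ynoate and the lower steric demand of the CH terminus require. The alkenylpalladium then inserts the Z-allylic alkene in a 5-exo-trig carbopalladation that forms C3–C4 and closes the lactone ring, and β-acetoxy elimination releases the vinyl group and returns divalent palladium, so no oxidant is needed and β-hydride elimination is shut off. The closest known reactions are the nucleophile-initiated cyclisation of 4-acetoxybut-2-enyl alkynoates under divalent palladium with nitrogen ligands, which has an enantioselective form, and the boronic-acid-initiated arylative cyclisation of enynes; this step merges the two, and the aryl-initiated enantioselective case on a propiolate is an extrapolation. C4 is the only new stereocentre and is set in the alkene insertion, where the tert-butyl group of the oxazoline differentiates the two faces of the Z-alkene held by the ester tether. Syn addition gives the E-benzylidene, although this geometry is erased in step 4. The step needs insertion to outrun protonolysis of the C3–Pd bond, which the five-atom tether, the absence of added acid and the nearly anhydrous aprotic medium favour, and on this ester class cyclisation is known to compete well even in acetic acid. It also needs palladium to stay divalent, which the phosphine-free, base-free conditions support, because zerovalent palladium would ionise the allylic esters.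

**Step 4**
Reactants: 6 (R,E)-3-(4-benzyloxy-3-methoxybenzylidene)-4-vinyldihydrofuran-2(3H)-one
Product: 8 (3R,4R)-3-(4-benzyloxy-3-methoxybenzyl)-4-vinyldihydrofuran-2(3H)-one, via C3-epimeric 3-benzyl-4-vinyl lactone mixture 7 (not isolated)
Conditions: Cu(OAc)2·H2O (3 mol %), 1,2-bis(diphenylphosphino)benzene (3 mol %), (EtO)2MeSiH (1.5 equiv), t-BuOH (3 equiv), toluene, rt; then DBU (1 equiv), 50 °C; chromatography
Reagents that add atoms: none
Why: A phosphine-ligated CuH species delivers hydride to C7 of the aryl-conjugated enoate and ignores the isolated vinyl group (catalytic conjugate reduction, turned over by the silane); protonation at C3 is expected anti to the vinyl group, that is mainly cis, so DBU then equilibrates C3 to the more stable trans (3R) arrangement while the non-acidic C4 is untouched. DBU is added only after 6 is consumed, since 6 would isomerise to the achiral endocyclic butenolide, and residual cis epimer is separated and recycled because it would later drift into the enantiomeric series.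

**Step 5**
Reactants: 8 (3R,4R)-3-(4-benzyloxy-3-methoxybenzyl)-4-vinyldihydrofuran-2(3H)-one
Product: 10 (3R,4R)-3-(4-benzyloxy-3-methoxybenzyl)-4-formyldihydrofuran-2(3H)-one, via 4-(1,2-dihydroxyethyl) lactone 9 (not isolated)
Conditions: K2OsO4·2H2O (2 mol %), NaIO4 (4 equiv), 2,6-lutidine (2 equiv), dioxane–H2O (3:1), rt; used crude
Reagents that add atoms: sodium periodate, [Na+].[O-]I(=O)(=O)=O (oxygen of the formyl group, passed on through the osmium oxo species); water, O
Why: Lemieux–Johnson cleavage: the osmium oxo species dihydroxylates the only alkene and periodate cleaves the diol and reoxidises osmium. 2,6-Lutidine keeps the medium near neutral, so the β-acyloxy aldehyde is neither eliminated nor over-oxidised, and trans is in any case the stable arrangement at C4.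

**Step 6**
Reactants: 10 (3R,4R)-3-(4-benzyloxy-3-methoxybenzyl)-4-formyldihydrofuran-2(3H)-one; 11 4-bromo-1,2-dimethoxybenzene
Product: 13 (3R,4R)-3-(4-benzyloxy-3-methoxybenzyl)-4-[hydroxy(3,4-dimethoxyphenyl)methyl]dihydrofuran-2(3H)-one as a mixture of C7' epimers, via (3,4-dimethoxyphenyl)magnesium bromide 12 (not isolated)
Conditions: 11, Mg, THF, rt; then 10, LaCl3·2LiCl (1 equiv), THF, −78 °C; aq NH4Cl at −78 °C
Reagents that add atoms: none
Why: Grignard formation and 1,2-addition to the aldehyde; at −78 °C with the oxophilic lanthanum salt the aldehyde reacts far faster than the lactone, and enolisation, which would open the ring by loss of the carboxylate, is held back. The configuration at C7' does not matter because the carbinol is oxidised in step 7.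

**Step 7**
Reactants: 13 (3R,4R)-3-(4-benzyloxy-3-methoxybenzyl)-4-[hydroxy(3,4-dimethoxyphenyl)methyl]dihydrofuran-2(3H)-one as a mixture of C7' epimers
Product: 14 (3R,4R)-3-(4-benzyloxy-3-methoxybenzyl)-4-(3,4-dimethoxybenzoyl)dihydrofuran-2(3H)-one
Conditions: Dess–Martin periodinane (1.3 equiv), CH2Cl2, 0 °C to rt
Reagents that add atoms: none
Why: Dess–Martin oxidation of a secondary benzylic alcohol without base, which protects the β-acyloxy ketone from elimination and C3 from epimerisation; C4, now α to the ketone, can only relax to the trans arrangement it already has.

**Step 8**
Reactants: 14 (3R,4R)-3-(4-benzyloxy-3-methoxybenzyl)-4-(3,4-dimethoxybenzoyl)dihydrofuran-2(3H)-one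
Product: 15 (3R,4R)-4-(3,4-dimethoxybenzoyl)-3-(4-hydroxy-3-methoxybenzyl)dihydrofuran-2(3H)-one
Conditions: H2 (1 atm), 10 % Pd/C, EtOAc, rt, monitored
Reagents that add atoms: none
Why: Neutral hydrogenolysis of the aryl benzyl ether, which is cleaved much faster than the electron-rich aryl ketone is reduced; the phenol is unmasked before the hydrogenolysis-prone carbinol exists.

**Step 9**
Reactants: 15 (3R,4R)-4-(3,4-dimethoxybenzoyl)-3-(4-hydroxy-3-methoxybenzyl)dihydrofuran-2(3H)-one
Product: 16 (3R,4R)-3-(4-hydroxy-3-methoxybenzyl)-4-[(S)-hydroxy(3,4-dimethoxyphenyl)methyl]dihydrofuran-2(3H)-one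
Conditions: RuCl[(S,S)-TsDPEN](p-cymene) (2 mol %), HCO2H–Et3N (5:2), EtOAc, 25 °C
Reagents that add atoms: none
Why: Noyori–Ikariya asymmetric transfer hydrogenation: the Ru–H and N–H pair transfers hydride and proton in an outer-sphere transition state in which ring B is held by a CH–π contact with the p-cymene ligand, so the (S,S)-catalyst should give the S carbinol as it does with simple aryl alkyl ketones (aryl ranks above C4 in the same way). The buffered, mildly acidic medium at room temperature should cause neither translactonisation by the new γ-hydroxyl, nor ionisation of the benzylic alcohol, nor epimerisation at C3.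

## Compound list

1 | (Z)-but-2-ene-1,4-diol | OC/C=C\CO | starting material
2 | (Z)-4-hydroxybut-2-en-1-yl acetate | CC(=O)OC/C=C\CO | intermediate
3 | propiolic acid | C#CC(=O)O | starting material
4 | (Z)-4-acetoxybut-2-en-1-yl propiolate | C#CC(=O)OC/C=C\COC(C)=O | intermediate
5 | (4-benzyloxy-3-methoxyphenyl)boronic acid | COc1cc(B(O)O)ccc1OCc1ccccc1 | starting material
6 | (R,E)-3-(4-benzyloxy-3-methoxybenzylidene)-4-vinyldihydrofuran-2(3H)-one | COc1cc(/C=C2/C(=O)OC[C@@H]2C=C)ccc1OCc1ccccc1 | intermediate
7 | (4R)-3-(4-benzyloxy-3-methoxybenzyl)-4-vinyldihydrofuran-2(3H)-one, mixture of C3 epimers | COc1cc(CC2C(=O)OC[C@@H]2C=C)ccc1OCc1ccccc1 | intermediate (not isolated)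
8 | (3R,4R)-3-(4-benzyloxy-3-methoxybenzyl)-4-vinyldihydrofuran-2(3H)-one | COc1cc(C[C@H]2C(=O)OC[C@@H]2C=C)ccc1OCc1ccccc1 | intermediate
9 | (3R,4R)-3-(4-benzyloxy-3-methoxybenzyl)-4-(1,2-dihydroxyethyl)dihydrofuran-2(3H)-one, both carbinol epimers | COc1cc(C[C@H]2C(=O)OC[C@@H]2C(O)CO)ccc1OCc1ccccc1 | intermediate (not isolated)
10 | (3R,4R)-3-(4-benzyloxy-3-methoxybenzyl)-4-formyldihydrofuran-2(3H)-one | COc1cc(C[C@H]2C(=O)OC[C@@H]2C=O)ccc1OCc1ccccc1 | intermediate
11 | 4-bromo-1,2-dimethoxybenzene | COc1ccc(Br)cc1OC | starting material
12 | (3,4-dimethoxyphenyl)magnesium bromide | COc1ccc([Mg]Br)cc1OC | intermediate (not isolated)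
13 | (3R,4R)-3-(4-benzyloxy-3-methoxybenzyl)-4-[hydroxy(3,4-dimethoxyphenyl)methyl]dihydrofuran-2(3H)-one, mixture of C7' epimers | COc1cc(C[C@H]2C(=O)OC[C@@H]2C(O)c2ccc(OC)c(OC)c2)ccc1OCc1ccccc1 | intermediate
14 | (3R,4R)-3-(4-benzyloxy-3-methoxybenzyl)-4-(3,4-dimethoxybenzoyl)dihydrofuran-2(3H)-one | COc1cc(C[C@H]2C(=O)OC[C@@H]2C(=O)c2ccc(OC)c(OC)c2)ccc1OCc1ccccc1 | intermediate
15 | (3R,4R)-4-(3,4-dimethoxybenzoyl)-3-(4-hydroxy-3-methoxybenzyl)dihydrofuran-2(3H)-one | COc1cc(C[C@H]2C(=O)OC[C@@H]2C(=O)c2ccc(OC)c(OC)c2)ccc1O | intermediate
16 | (3R,4R)-3-(4-hydroxy-3-methoxybenzyl)-4-[(S)-hydroxy(3,4-dimethoxyphenyl)methyl]dihydrofuran-2(3H)-one | COc1cc(C[C@H]2C(=O)OC[C@@H]2[C@H](O)c2ccc(OC)c(OC)c2)ccc1O | target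

## Step count and risk

Total: 9 steps. Longest linear sequence: 9 steps (1, 2, 4, 6, 8, 10, 13, 14, 15, 16); 3, 5 and 11 enter as purchased partners.

**Step 3 (key step).**
- **What may go wrong:** protonolysis of the C3–palladium bond before the alkene inserts (simple hydroarylation); acetylide formation and coupling at the terminal alkyne; reduction to zerovalent palladium followed by ionisation of the allylic esters and allyl–aryl coupling; and weak facial discrimination, because the aryl group sits syn to palladium, unlike in the nucleophile-initiated variant for which ligand control is known.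
- **Fallback (sets out from 4, returns at 8):** 4 is cyclised with LiBr and Pd(OAc)2 plus a chiral pyridine–oxazoline or bisoxazoline ligand in acetic acid at room temperature. Anti bromopalladation, the same 5-exo insertion and β-acetoxy elimination should give (R,Z)-3-(bromomethylene)-4-vinyldihydrofuran-2(3H)-one F1; the ligand would need re-tuning for bromide. Suzuki–Miyaura coupling of F1 with 5 (Pd(OAc)2, SPhos, KF, THF, room temperature) gives (R,Z)-3-(4-benzyloxy-3-methoxybenzylidene)-4-vinyldihydrofuran-2(3H)-one F2. The Z geometry is harmless because C7 becomes a methylene: F2 is taken through the conditions of step 4 and joins the route at 8.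

**Step 4.**
- **What may go wrong:** incomplete equilibration, because the vinyl group is small and the trans preference may be modest, with leakage of cis material into the enantiomeric series once C4 becomes acidic; and base-induced double-bond migration if any 6 survives the reduction.
- **Fallback (sets out from 7, isolated without base; returns at 10):** the C4 substituent is enlarged before equilibration. Cross-metathesis of 7 with 2-methyl-2-butene (second-generation Hoveyda–Grubbs catalyst, CH2Cl2, 40 °C) gives (4R)-3-(4-benzyloxy-3-methoxybenzyl)-4-(2-methylprop-1-en-1-yl)dihydrofuran-2(3H)-one as a C3-epimer mixture F3. Its equilibration with DBU should lie further on the trans side and give the (3R,4R) isomer F4. The Lemieux–Johnson conditions of step 5 applied to F4 give 10.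

**Step 6.**
- **What may go wrong:** deprotonation of the α-branched aldehyde by the basic organometallic with ring-opening elimination of the carboxylate; competing attack on the lactone; and translactonisation of the magnesium alkoxide on warming.
- **Fallback (sets out from 10, returns at 14, replacing steps 6 and 7):** Pinnick oxidation (NaClO2, NaH2PO4, 2-methyl-2-butene, t-BuOH–H2O) gives (3R,4R)-4-(4-benzyloxy-3-methoxybenzyl)-5-oxotetrahydrofuran-3-carboxylic acid F5. Thioesterification (EtSH, DCC, cat. DMAP) gives S-ethyl (3R,4R)-4-(4-benzyloxy-3-methoxybenzyl)-5-oxotetrahydrofuran-3-carbothioate F6. Liebeskind–Srogl coupling of F6 with purchased (3,4-dimethoxyphenyl)boronic acid (Pd2(dba)3, tri(2-furyl)phosphine, copper thiophene-2-carboxylate, THF, 50 °C) gives 14 under neutral conditions.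

**Step 8.**
- **What may go wrong:** over-reduction of the aryl ketone to the carbinol and further to the methylene compound if hydrogen uptake is not stopped in time.
- **Fallback (sets out from 14, returns at 15):** Lewis-acid debenzylation with BCl3 and pentamethylbenzene as cation scavenger in CH2Cl2 at −78 °C, which leaves ketone, lactone and methyl ethers alone; no new compound is made (F0).

**Step 9.**
- **What may go wrong:** slow hydride transfer to a hindered, electron-rich ketone, and a mismatch between the catalyst's preference and the Felkin bias of C4, giving poor facial selectivity at C7'. A residual enantiomeric impurity from step 4 would appear here as a separable diastereomer.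
- **Fallback (sets out from 15, returns at 16):** the stereocontrol principle is changed to Corey–Bakshi–Shibata reduction with (R)-2-methyl-CBS-oxazaborolidine and BH3·SMe2 in THF at −30 °C, with one extra equivalent of borane for the phenol. Here the aryl group acts as the large substituent on the boron-bound ketone; no new compound is made (F0).

## Further compounds

F1 | step 3 | (R,Z)-3-(bromomethylene)-4-vinyldihydrofuran-2(3H)-one | Br/C=C1\C(=O)OC[C@@H]1C=C
F2 | step 3 | (R,Z)-3-(4-benzyloxy-3-methoxybenzylidene)-4-vinyldihydrofuran-2(3H)-one | COc1cc(/C=C2\C(=O)OC[C@@H]2C=C)ccc1OCc1ccccc1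
F3 | step 4 | (4R)-3-(4-benzyloxy-3-methoxybenzyl)-4-(2-methylprop-1-en-1-yl)dihydrofuran-2(3H)-one, mixture of C3 epimers | COc1cc(CC2C(=O)OC[C@@H]2C=C(C)C)ccc1OCc1ccccc1
F4 | step 4 | (3R,4R)-3-(4-benzyloxy-3-methoxybenzyl)-4-(2-methylprop-1-en-1-yl)dihydrofuran-2(3H)-one | COc1cc(C[C@H]2C(=O)OC[C@@H]2C=C(C)C)ccc1OCc1ccccc1
F5 | step 6 | (3R,4R)-4-(4-benzyloxy-3-methoxybenzyl)-5-oxotetrahydrofuran-3-carboxylic acid | COc1cc(C[C@H]2C(=O)OC[C@@H]2C(=O)O)ccc1OCc1ccccc1
F6 | step 6 | S-ethyl (3R,4R)-4-(4-benzyloxy-3-methoxybenzyl)-5-oxotetrahydrofuran-3-carbothioate | COc1cc(C[C@H]2C(=O)OC[C@@H]2C(=O)SCC)ccc1OCc1ccccc1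
F0 | step 8 | none | none
F0 | step 9 | none | none
A1 | alternative 1 | 3-[(S)-(tert-butyldimethylsilyloxy)(3,4-dimethoxyphenyl)methyl]cyclobutanone | O=C1CC(C1)[C@H](O[Si](C)(C)C(C)(C)C)c1ccc(OC)c(OC)c1
A2 | alternative 1 | (R)-4-[(S)-(tert-butyldimethylsilyloxy)(3,4-dimethoxyphenyl)methyl]dihydrofuran-2(3H)-one | O=C1C[C@H](CO1)[C@H](O[Si](C)(C)C(C)(C)C)c1ccc(OC)c(OC)c1
A3 | alternative 1 | 4-benzyloxy-3-methoxybenzyl bromide | COc1cc(CBr)ccc1OCc1ccccc1
A4 | alternative 1 | (3R,4R)-3-(4-benzyloxy-3-methoxybenzyl)-4-[(S)-(tert-butyldimethylsilyloxy)(3,4-dimethoxyphenyl)methyl]dihydrofuran-2(3H)-one | COc1cc(C[C@H]2C(=O)OC[C@@H]2[C@H](O[Si](C)(C)C(C)(C)C)c2ccc(OC)c(OC)c2)ccc1OCc1ccccc1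
A5 | alternative 2 | (R)-2-(4-benzyloxy-3-methoxybenzyl)-4-(3,4-dimethoxyphenyl)-4-oxobutanoic acid | COc1cc(C[C@H](CC(=O)c2ccc(OC)c(OC)c2)C(=O)O)ccc1OCc1ccccc1
A6 | alternative 2 | (3R,4R)-3-(4-benzyloxy-3-methoxybenzyl)-4-(3,4-dimethoxybenzoyl)dihydrofuran-2(3H)-one | COc1cc(C[C@H]2C(=O)OC[C@@H]2C(=O)c2ccc(OC)c(OC)c2)ccc1OCc1ccccc1
A7 | alternative 3 | (2R,3S)-2-[(4-benzyloxy-3-methoxyphenyl)ethynyl]-3-(tert-butyldimethylsilyloxy)-3-(3,4-dimethoxyphenyl)propan-1-ol | COc1cc(C#C[C@H](CO)[C@H](O[Si](C)(C)C(C)(C)C)c2ccc(OC)c(OC)c2)ccc1OCc1ccccc1
A8 | alternative 3 | (R,E)-3-(4-benzyloxy-3-methoxybenzylidene)-4-[(S)-(tert-butyldimethylsilyloxy)(3,4-dimethoxyphenyl)methyl]dihydrofuran-2(3H)-one | COc1cc(/C=C2/C(=O)OC[C@@H]2[C@H](O[Si](C)(C)C(C)(C)C)c2ccc(OC)c(OC)c2)ccc1OCc1ccccc1
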